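**Retrosynthetic overview**
1. Rings are lettered A–F along the chain (A = terminal 2,4,6-trioxygenated ring, F = terminal 3,4,5-trioxygenated ring). The plan rests on ring D, which has five contiguous oxygens (aryl ethers at D1 to C4 and at D6 to E1, hydroxyls at D3, D4, D5) and one hydrogen at D2.
2. D3–D6 are read as the four carbons of squaric acid and D1–D2 as an ethynyl ether on the C4 oxygen. Cutting D2–D3 and D1–D6 gives ABC ethynyl ether 19 and EF-oxy cyclobutenone 29.
3. For 19, two Ullmann couplings each join a hindered phenol to a formyl-activated bromide. Baeyer–Villiger oxidation turns each formyl group into the next phenol, and trichloroethylene followed by BuLi makes the alkyne.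
4. For 29, Chan–Lam coupling and Baeyer–Villiger oxidation give the EF phenol, which displaces chloride from methyl squarate chloride (exchange of OMe in dimethyl squarate by a phenol would run uphill). Site-selective hydride addition and O-methylation follow.
5. Rings A, B, C, E and F are bought as arenes. Ring D is the only ring built and is built last. The endgame is global demethylation, purification as the peracetate and deacetylation.

Key step: step 15

Remark: the target has no stereocentre and no hindered axis, so it is achiral and no enantiocontrol is needed. Compounds 5, 28, 29, 31 and 33 are racemic and their centres are erased later. The target 35 first appears as crude material in step 16 and is delivered pure in step 17.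

**Step 1**
Reactants: 1 2,4,6-trimethoxybenzaldehyde
Product: 3 2,4,6-trimethoxyphenol, via aryl formate 2 (not isolated)
Conditions: mCPBA, CH2Cl2, 0 °C → rt; aq NaHCO3 wash; K2CO3 (cat.), MeOH, Ar, rt
Reagents that add atoms: 3-chloroperoxybenzoic acid OOC(=O)c1cccc(Cl)c1
Why: Baeyer–Villiger oxidation, in which the trimethoxyphenyl group migrates far better than hydrogen in the Criegee adduct, followed by base-catalysed methanolysis of the formate.

**Step 2**
Reactants: 4 5-bromo-1,2,3-trimethoxybenzene
Product: 6 6-bromo-2,3,4-trimethoxybenzaldehyde, via chloro(methoxy)methyl arene 5 (not isolated)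
Conditions: Cl2CHOMe, TiCl4, CH2Cl2, −20 → 0 °C; ice-water
Reagents that add atoms: dichloromethyl methyl ether COC(Cl)Cl; water O
Why: Rieche formylation (electrophilic aromatic substitution); the two free positions of 4 are equivalent and each lies ortho and para to methoxy groups, so only one aldehyde can form.

**Step 3**
Reactants: 3 2,4,6-trimethoxyphenol; 6 6-bromo-2,3,4-trimethoxybenzaldehyde
Product: 7 AB aldehyde, 2,3,4-trimethoxy-6-(2,4,6-trimethoxyphenoxy)benzaldehyde
Conditions: CuI (10 mol %), picolinic acid (20 mol %), K3PO4, DMSO, 90 °C, Ar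
Reagents that add atoms: none
Why: Ligand-assisted Ullmann diaryl ether coupling; the bromide has only one ortho substituent, a formyl group that speeds its reaction with copper, and picolinic acid ligation is the established remedy for 2,6-disubstituted phenols.

**Step 4**
Reactants: 7 AB aldehyde
Product: 9 AB phenol, 2,3,4-trimethoxy-6-(2,4,6-trimethoxyphenoxy)phenol, via AB formate 8 (not isolated)
Conditions: mCPBA, NaHCO3, CH2Cl2, 0 °C; aq wash; K2CO3 (cat.), MeOH, Ar, rt
Reagents that add atoms: 3-chloroperoxybenzoic acid OOC(=O)c1cccc(Cl)c1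
Why: Baeyer–Villiger oxidation of an aldehyde with oxygen at both ortho positions and at the para position, so aryl migration is strongly favoured, and the formate shields the oxidisable phenol until the peracid is gone.

**Step 5**
Reactants: 9 AB phenol; 10 4-bromo-2,6-dimethoxybenzaldehyde
Product: 11 ABC aldehyde, 2,6-dimethoxy-4-[2,3,4-trimethoxy-6-(2,4,6-trimethoxyphenoxy)phenoxy]benzaldehyde
Conditions: CuI (10 mol %), picolinic acid (20 mol %), K3PO4, DMSO, 90 °C, Ar
Reagents that add atoms: none
Why: Ullmann diaryl ether coupling in which all the crowding sits on the phenol, while the bromide is free at both ortho positions and activated by the para formyl group.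

**Step 6**
Reactants: 11 ABC aldehyde
Product: 13 ABC phenol, 2,6-dimethoxy-4-[2,3,4-trimethoxy-6-(2,4,6-trimethoxyphenoxy)phenoxy]phenol, via ABC formate 12 (not isolated)
Conditions: mCPBA, NaHCO3, CH2Cl2, 0 °C; aq wash; K2CO3 (cat.), MeOH, Ar, rt
Reagents that add atoms: 3-chloroperoxybenzoic acid OOC(=O)c1cccc(Cl)c1
Why: Baeyer–Villiger oxidation of a 2,4,6-trioxygenated benzaldehyde, the same substrate type as in step 1, which unmasks the C4 hydroxyl without any protecting group.

**Step 7**
Reactants: 13 ABC phenol; 14 trichloroethylene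
Product: 16 ABC (E)-1,2-dichlorovinyl ether, via dichloroacetylene 15 (not isolated)
Conditions: K2CO3, DMF, 70 °C, Ar
Reagents that add atoms: none
Why: Elimination–addition route to 1,2-dichlorovinyl ethers; base removes HCl from 14, and the phenoxide adds anti to linear 15, which sets the E geometry and is small enough to reach an oxygen flanked by two methoxy groups.

**Step 8**
Reactants: 16 ABC (E)-1,2-dichlorovinyl ether
Product: 19 ABC ethynyl ether, via chloroethynyl ether 17 (not isolated), via lithium acetylide 18 (not isolated)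
Conditions: n-BuLi (2.5 equiv), THF, −78 → −40 °C; H2O, −78 °C; rapid filtration through basic alumina, used at once
Reagents that add atoms: none
Why: β-Elimination of HCl followed by chlorine–lithium exchange and protonation, the standard conversion of dichlorovinyl ethers into ynol ethers; any aryl lithiation by excess butyllithium is reversed in the same quench.

**Step 9**
Reactants: 20 syringaldehyde (4-hydroxy-3,5-dimethoxybenzaldehyde); 21 3,4,5-trimethoxyphenylboronic acid
Product: 22 EF aldehyde, 3,5-dimethoxy-4-(3,4,5-trimethoxyphenoxy)benzaldehyde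
Conditions: 21 (2.5 equiv), Cu(OAc)2 (1 equiv), pyridine, 4 Å MS, CH2Cl2, dry air, rt
Reagents that add atoms: none
Why: Chan–Lam coupling, which tolerates acidic phenols with two ortho substituents; the formyl group also protects this phenol from oxidation by copper(II) and air.

**Step 10**
Reactants: 22 EF aldehyde
Product: 24 EF phenol, 3,5-dimethoxy-4-(3,4,5-trimethoxyphenoxy)phenol, via EF formate 23 (not isolated)
Conditions: mCPBA, CH2Cl2, rt; aq NaHCO3 wash; K2CO3 (cat.), MeOH, Ar, rt
Reagents that add atoms: 3-chloroperoxybenzoic acid OOC(=O)c1cccc(Cl)c1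
Why: Baeyer–Villiger oxidation in which the para aryloxy donor directs aryl migration, as with 3,4,5-trialkoxybenzaldehydes.

**Step 11**
Reactants: 25 3,4-dichlorocyclobut-3-ene-1,2-dione (squaryl dichloride)
Product: 26 3-chloro-4-methoxycyclobut-3-ene-1,2-dione
Conditions: MeOH (1.0 equiv), CH2Cl2, 0 °C → rt
Reagents that add atoms: methanol CO
Why: Addition–elimination on a vinylogous acid chloride; the methoxy group that enters lowers the electrophilicity of the ring, so the reaction can be stopped after one substitution.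

**Step 12**
Reactants: 26 3-chloro-4-methoxycyclobut-3-ene-1,2-dione; 24 EF phenol
Product: 27 aryl methyl squarate, 3-[3,5-dimethoxy-4-(3,4,5-trimethoxyphenoxy)phenoxy]-4-methoxycyclobut-3-ene-1,2-dione
Conditions: iPr2NEt (1.2 equiv), CH2Cl2, −40 → 0 °C; dry work-up
Reagents that add atoms: none
Why: Addition–elimination of the unhindered E1 phenol on the vinylogous acid chloride; chloride loss makes aryl ester formation irreversible, which a transesterification with release of methanol could not be.

**Step 13**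
Reactants: 27 aryl methyl squarate
Product: 28 rac-2-(EF-oxy)-4-hydroxy-3-methoxycyclobut-2-en-1-one
Conditions: LiAlH(OtBu)3 (1.05 equiv), THF, −78 °C; pH 7 buffer
Reagents that add atoms: none
Why: 1,2-Reduction of a squaric diester with a bulky alkoxyaluminium hydride, as used on dialkyl squarates; the carbonyl next to C–OMe is the vinylogous aryl ester (weaker donor) and the less crowded one, so hydride should add there and leave the carbonyl beside the EF-oxy carbon, and the new carbinol centre is racemic and is erased in step 15.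

**Step 14**
Reactants: 28 rac-2-(EF-oxy)-4-hydroxy-3-methoxycyclobut-2-en-1-one
Product: 29 rac-2-(EF-oxy)-3,4-dimethoxycyclobut-2-en-1-one
Conditions: MeI, Ag2O, 4 Å MS, CH2Cl2, rt, dark
Reagents that add atoms: iodomethane CI
Why: Purdie methylation under neutral conditions avoids acid-induced loss of the C4 oxygen, and capping the hydroxyl blocks the thermal rearrangement of 4-hydroxycyclobutenones to butenolides.

**Step 15**
Reactants: 19 ABC ethynyl ether; 29 rac-2-(EF-oxy)-3,4-dimethoxycyclobut-2-en-1-one
Product: 34 pentadecamethyl hexamer phenol (free OH at D3), via vinylketene 30 (not isolated), via vinylcyclobutenone 31 (not isolated), via dienylketene 32 (not isolated), via cyclohexadienone 33 (not isolated)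
Conditions: 19 (1.5 equiv), toluene (0.5 M), degassed, sealed tube, 110 °C then 140 °C
Reagents that add atoms: none
Why: Proposed new method: at about 110 °C the C1–C4 bond of 29 should break in a conrotatory 4π opening (C4 methoxy turning outward) to give vinylketene 30, and the H-bearing alkyne carbon of 19, made nucleophilic by the aryloxy oxygen, should add to the ketene carbonyl carbon in a [2+2] that makes D2–D3 and D1–D6 and gives vinylcyclobutenone 31. A second 4π opening of 31, in which the EF-oxy donor turns outward and so points the dimethoxyvinyl arm at the new ketene, gives dienylketene 32; ring D then closes by disrotatory 6π electrocyclisation (D3–D4 bond) to dienone 33, which enolises to phenol 34. The closest known reaction type is the Danheiser benzannulation of cyclobutenones with alkoxy-, siloxy- or amino-substituted alkynes; new here are the 2,3,4-trioxygenated, squarate-derived cyclobutenone and the aryl ethynyl ether as partners. No lasting stereocentre is created: the centres of 29, 31 and 33 are racemic and vanish on aromatisation. Two selectivities are needed, head-to-carbonyl orientation with [2+2] rather than [4+2] periselectivity, which the oxygen-polarised alkyne and the in-plane ketene LUMO secure, and trapping of 30 ahead of its dimerisation, which the reversible ring opening (low standing concentration of 30), the high concentration and the excess of 19 secure. Because the oxygen of 19 carries an aryl group without an sp3 C–H, the retro-ene fragmentation that consumes alkyl ynol ethers on heating has no pathway.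

**Step 16**
Reactants: 34 pentadecamethyl hexamer phenol
Product: 36 hexadecaacetate of the target, via crude hexadecaphenol 35 (not isolated)
Conditions: BBr3 (40 equiv), CH2Cl2, −78 °C → rt; ice-water, EtOAc, Ar; crude: Ac2O, pyridine, rt; chromatography
Reagents that add atoms: acetic anhydride CC(=O)OC(C)=O
Why: Lewis-acid ether cleavage in which bromide attacks only the sp3 methyl carbons of the boron-complexed ethers, so the five diaryl ether bonds remain, and acetylation turns the air-sensitive crude polyphenol into a stable compound that can be chromatographed.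

**Step 17**
Reactants: 36 hexadecaacetate of the target
Product: 35 target hexamer (hexadecaphenol)
Conditions: NaOMe (1.1 equiv per acetate), degassed MeOH–THF, Ar, 0 °C; AcOH; Sephadex LH-20 under Ar
Reagents that add atoms: none
Why: Zemplén-type transesterification of aryl acetates with exclusion of oxygen; acidic methanol is avoided because the 1,3,5-trioxygenated rings A, C and E can exchange their ether oxygens through keto tautomers.

**Compound list**
1 | 2,4,6-trimethoxybenzaldehyde | COc1cc(OC)c(C=O)c(OC)c1 | starting material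
2 | 2,4,6-trimethoxyphenyl formate | COc1cc(OC)c(OC=O)c(OC)c1 | intermediate
3 | 2,4,6-trimethoxyphenol | COc1cc(OC)c(O)c(OC)c1 | intermediate
4 | 5-bromo-1,2,3-trimethoxybenzene | COc1cc(Br)cc(OC)c1OC | starting material
5 | rac-1-bromo-2-[chloro(methoxy)methyl]-3,4,5-trimethoxybenzene | COC(Cl)c1c(Br)cc(OC)c(OC)c1OC | intermediate
6 | 6-bromo-2,3,4-trimethoxybenzaldehyde | O=Cc1c(Br)cc(OC)c(OC)c1OC | intermediate
7 | AB aldehyde | O=Cc1c(OC)c(OC)c(OC)cc1Oc2c(OC)cc(OC)cc2OC | intermediate
8 | AB formate | O=COc1c(OC)c(OC)c(OC)cc1Oc2c(OC)cc(OC)cc2OC | intermediate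
9 | AB phenol | Oc1c(OC)c(OC)c(OC)cc1Oc2c(OC)cc(OC)cc2OC | intermediate
10 | 4-bromo-2,6-dimethoxybenzaldehyde | O=Cc1c(OC)cc(Br)cc1OC | starting material
11 | ABC aldehyde | O=Cc1c(OC)cc(Oc2c(OC)c(OC)c(OC)cc2Oc3c(OC)cc(OC)cc3OC)cc1OC | intermediate
12 | ABC formate | O=COc1c(OC)cc(Oc2c(OC)c(OC)c(OC)cc2Oc3c(OC)cc(OC)cc3OC)cc1OC | intermediate
13 | ABC phenol | Oc1c(OC)cc(Oc2c(OC)c(OC)c(OC)cc2Oc3c(OC)cc(OC)cc3OC)cc1OC | intermediate
14 | trichloroethylene | ClC=C(Cl)Cl | starting material
15 | dichloroacetylene | ClC#CCl | intermediate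
16 | ABC (E)-1,2-dichlorovinyl ether | Cl/C=C(/Cl)Oc1c(OC)cc(Oc2c(OC)c(OC)c(OC)cc2Oc3c(OC)cc(OC)cc3OC)cc1OC | intermediate
17 | ABC chloroethynyl ether | ClC#COc1c(OC)cc(Oc2c(OC)c(OC)c(OC)cc2Oc3c(OC)cc(OC)cc3OC)cc1OC | intermediate
18 | ABC lithium aryloxyacetylide | [Li]C#COc1c(OC)cc(Oc2c(OC)c(OC)c(OC)cc2Oc3c(OC)cc(OC)cc3OC)cc1OC | intermediate
19 | ABC ethynyl ether | C#COc1c(OC)cc(Oc2c(OC)c(OC)c(OC)cc2Oc3c(OC)cc(OC)cc3OC)cc1OC | intermediate
20 | syringaldehyde | O=Cc1cc(OC)c(O)c(OC)c1 | starting material
21 | 3,4,5-trimethoxyphenylboronic acid | COc1cc(B(O)O)cc(OC)c1OC | starting material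
22 | EF aldehyde | O=Cc1cc(OC)c(Oc2cc(OC)c(OC)c(OC)c2)c(OC)c1 | intermediate
23 | EF formate | O=COc1cc(OC)c(Oc2cc(OC)c(OC)c(OC)c2)c(OC)c1 | intermediate
24 | EF phenol | Oc1cc(OC)c(Oc2cc(OC)c(OC)c(OC)c2)c(OC)c1 | intermediate
25 | 3,4-dichlorocyclobut-3-ene-1,2-dione | O=C1C(=O)C(Cl)=C1Cl | starting material
26 | 3-chloro-4-methoxycyclobut-3-ene-1,2-dione | COC1=C(Cl)C(=O)C1=O | intermediate
27 | EF-aryl methyl squarate | COC1=C(Oc2cc(OC)c(Oc3cc(OC)c(OC)c(OC)c3)c(OC)c2)C(=O)C1=O | intermediate
28 | rac-2-(EF-oxy)-4-hydroxy-3-methoxycyclobut-2-en-1-one | O=C1C(Oc2cc(OC)c(Oc3cc(OC)c(OC)c(OC)c3)c(OC)c2)=C(OC)C1O | intermediate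
29 | rac-2-(EF-oxy)-3,4-dimethoxycyclobut-2-en-1-one | O=C1C(Oc2cc(OC)c(Oc3cc(OC)c(OC)c(OC)c3)c(OC)c2)=C(OC)C1OC | intermediate
30 | (Z)-2-(EF-oxy)-3,4-dimethoxybuta-1,3-dien-1-one (vinylketene) | O=C=C(Oc1cc(OC)c(Oc2cc(OC)c(OC)c(OC)c2)c(OC)c1)/C(OC)=C/OC | intermediate
31 | rac-3-(ABC-oxy)-4-(EF-oxy)-4-[(Z)-1,2-dimethoxyvinyl]cyclobut-2-en-1-one | O=C1C=C(Oc2c(OC)cc(Oc3c(OC)c(OC)c(OC)cc3Oc4c(OC)cc(OC)cc4OC)cc2OC)C1(Oc5cc(OC)c(Oc6cc(OC)c(OC)c(OC)c6)c(OC)c5)/C(OC)=C/OC | intermediate
32 | 3-(ABC-oxy)-4-(EF-oxy)-5,6-dimethoxyhexa-1,3,5-trien-1-one (dienylketene) | O=C=C/C(Oc2c(OC)cc(Oc3c(OC)c(OC)c(OC)cc3Oc4c(OC)cc(OC)cc4OC)cc2OC)=C(/Oc5cc(OC)c(Oc6cc(OC)c(OC)c(OC)c6)c(OC)c5)\C(OC)=C\OC | intermediate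
33 | rac-3-(ABC-oxy)-4-(EF-oxy)-5,6-dimethoxycyclohexa-2,4-dien-1-one | O=C1C=C(Oc2c(OC)cc(Oc3c(OC)c(OC)c(OC)cc3Oc4c(OC)cc(OC)cc4OC)cc2OC)C(Oc5cc(OC)c(Oc6cc(OC)c(OC)c(OC)c6)c(OC)c5)=C(OC)C1OC | intermediate
34 | pentadecamethyl hexamer phenol (free OH at D3) | Oc1cc(Oc2c(OC)cc(Oc3c(OC)c(OC)c(OC)cc3Oc4c(OC)cc(OC)cc4OC)cc2OC)c(Oc5cc(OC)c(Oc6cc(OC)c(OC)c(OC)c6)c(OC)c5)c(OC)c1OC | intermediate
35 | CNP0218077.0, hexadecaphenol (crude in step 16, pure from step 17) | Oc1cc(O)c(Oc2cc(O)c(O)c(O)c2Oc2cc(O)c(Oc3cc(O)c(O)c(O)c3Oc3cc(O)c(Oc4cc(O)c(O)c(O)c4)c(O)c3)c(O)c2)c(O)c1 | target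
36 | hexadecaacetate of 35 | CC(=O)Oc1cc(Oc2c(OC(C)=O)cc(Oc3c(OC(C)=O)c(OC(C)=O)c(OC(C)=O)cc3Oc4c(OC(C)=O)cc(OC(C)=O)cc4OC(C)=O)cc2OC(C)=O)c(Oc5cc(OC(C)=O)c(Oc6cc(OC(C)=O)c(OC(C)=O)c(OC(C)=O)c6)c(OC(C)=O)c5)c(OC(C)=O)c1OC(C)=O | intermediate

**Totals**
Total step count: 17.
Longest linear sequence: 10 steps (1, 3, 4, 5, 6, 7, 8, 15, 16, 17).

**Steps most likely to fail**

1. **Step 15 (Proposed new method).**
   - *What may go wrong:* The electron-rich vinylketene may be too weak an electrophile. It could then return to the cyclobutenone, dimerise or acylate the product phenol faster than the alkyne captures it. The ynol ether may also oligomerise at the temperature that ring opening needs.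
   - *Fallback:* Known chemistry only, re-using reactions already run earlier in the route. It sets out from ABC phenol 13.
     - Ullmann coupling of 13 with bromoaldehyde 6 under the conditions of step 3 should give the ABCD aldehyde F1.
     - Baeyer–Villiger oxidation through the ABCD formate F2, then methanolysis, should give the ABCD phenol F3.
     - Ullmann coupling of F3 with 10 as in step 5 should give the ABCDE aldehyde F4.
     - A second Baeyer–Villiger oxidation through the ABCDE formate F5 should give the ABCDE phenol F6.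
     - Ullmann coupling of F6 with bromide 4 under argon should give the hexadecamethyl ether F7. This is chosen over an oxidative copper(II) coupling because F6 is easily oxidised.
     - F7 takes the place of 34 in step 16, so the fallback comes back to the route at 35.

2. **Step 13.**
   - *What may go wrong:* Hydride attack may be spread over both carbonyl groups (poor site selectivity), with some displacement of the aryloxy group.
   - *Fallback:* The site question is removed by symmetry. The fallback sets out from 24 and 25.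
     - Two equivalents of 24 with 25 and iPr2NEt should give the bis(EF-aryl) squarate F8, whose carbonyl groups are equivalent.
     - Reduction of F8 as in step 13 should give rac-2,3-bis(EF-oxy)-4-hydroxycyclobut-2-en-1-one F9.
     - In F9 only the aryloxy group on C3 is a vinylogous ester leaving group. Brief treatment with MeOH and catalytic Et3N at 0 °C should therefore exchange that group alone, in the downhill direction.
     - The fallback comes back to the route at 28, and one equivalent of 24 is recovered.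

3. **Step 16.**
   - *What may go wrong:* Cleavage of the fifteen methyl ethers may be incomplete once partly cleaved borates precipitate. Acid-induced ether exchange at rings A, C and E and air oxidation during the aqueous work-up are further risks.
   - *Fallback:* It sets out from 34.
     - Reductive silylative dealkylation (Piers–Rubinsztajn reaction: Et3SiH in excess, B(C6F5)3 cat., toluene, rt) should convert every OMe and the free OH into a silyl ether. The product is the hexadecakis(triethylsilyl) ether F10, a neutral, lipophilic compound that can be chromatographed.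
     - HF·pyridine in THF at 0 °C under argon should then release the polyphenol.
     - The fallback comes back to the route at 35 and bypasses 36.

**Further compounds**
F1 | step 15 | ABCD aldehyde | O=Cc1c(OC)c(OC)c(OC)cc1Oc2c(OC)cc(Oc3c(OC)c(OC)c(OC)cc3Oc4c(OC)cc(OC)cc4OC)cc2OC
F2 | step 15 | ABCD formate | O=COc1c(OC)c(OC)c(OC)cc1Oc2c(OC)cc(Oc3c(OC)c(OC)c(OC)cc3Oc4c(OC)cc(OC)cc4OC)cc2OC
F3 | step 15 | ABCD phenol | Oc1c(OC)c(OC)c(OC)cc1Oc2c(OC)cc(Oc3c(OC)c(OC)c(OC)cc3Oc4c(OC)cc(OC)cc4OC)cc2OC
F4 | step 15 | ABCDE aldehyde | O=Cc1c(OC)cc(Oc2c(OC)c(OC)c(OC)cc2Oc3c(OC)cc(Oc4c(OC)c(OC)c(OC)cc4Oc5c(OC)cc(OC)cc5OC)cc3OC)cc1OC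
F5 | step 15 | ABCDE formate | O=COc1c(OC)cc(Oc2c(OC)c(OC)c(OC)cc2Oc3c(OC)cc(Oc4c(OC)c(OC)c(OC)cc4Oc5c(OC)cc(OC)cc5OC)cc3OC)cc1OC
F6 | step 15 | ABCDE phenol | Oc1c(OC)cc(Oc2c(OC)c(OC)c(OC)cc2Oc3c(OC)cc(Oc4c(OC)c(OC)c(OC)cc4Oc5c(OC)cc(OC)cc5OC)cc3OC)cc1OC
F7 | step 15 | hexadecamethyl ether of the target | COc1cc(Oc2c(OC)cc(Oc3c(OC)c(OC)c(OC)cc3Oc4c(OC)cc(Oc5c(OC)c(OC)c(OC)cc5Oc6c(OC)cc(OC)cc6OC)cc4OC)cc2OC)cc(OC)c1OC
F8 | step 13 | bis(EF-aryl) squarate | O=C1C(=O)C(Oc2cc(OC)c(Oc3cc(OC)c(OC)c(OC)c3)c(OC)c2)=C1Oc4cc(OC)c(Oc5cc(OC)c(OC)c(OC)c5)c(OC)c4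
F9 | step 13 | rac-2,3-bis(EF-oxy)-4-hydroxycyclobut-2-en-1-one | O=C1C(Oc2cc(OC)c(Oc3cc(OC)c(OC)c(OC)c3)c(OC)c2)=C(Oc4cc(OC)c(Oc5cc(OC)c(OC)c(OC)c5)c(OC)c4)C1O
F10 | step 16 | hexadecakis(triethylsilyl) ether of the target | CC[Si](CC)(CC)Oc1cc(Oc2c(O[Si](CC)(CC)CC)cc(Oc3c(O[Si](CC)(CC)CC)c(O[Si](CC)(CC)CC)c(O[Si](CC)(CC)CC)cc3Oc4c(O[Si](CC)(CC)CC)cc(O[Si](CC)(CC)CC)cc4O[Si](CC)(CC)CC)cc2O[Si](CC)(CC)CC)c(Oc5cc(O[Si](CC)(CC)CC)c(Oc6cc(O[Si](CC)(CC)CC)c(O[Si](CC)(CC)CC)c(O[Si](CC)(CC)CC)c6)c(O[Si](CC)(CC)CC)c5)c(O[Si](CC)(CC)CC)c1O[Si](CC)(CC)CC
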